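## Retrosynthetic overview

- The target is traced back to its dehydro congener, in which the two ring-fusion carbons shared by pyran A (the 2,2-dimethylpyran on quinolinone A) and the cyclohexane ring C form a C=C bond. Syn-hydrogenation from the convex face of that alkene sets both fusion centres last.
- The dehydro hexacycle is cut at two ring C bonds: the CH2–C(CH3)(O) bond to the quaternary carbon of pyran B (the bridging pyran on quinolinone B), and the bond between the two ring-fusion carbons. A third cut, the O–C(CH3)2 bond of pyran A, falls in the same operation. This gives a pyran B methyl ketal carrying a 2-methylpropenyl group and the bis-silyl dienol ether of 3-acetyl-4-hydroxy-1-methylquinolin-2-one.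
- The ketal comes from an enantioselective Michael addition of 4-hydroxy-1-methylquinolin-2-one to 6-methylhepta-3,5-dien-2-one, followed by ketalisation. The dienol ether comes from the same quinolinone by C-acetylation and silylation.
- Ring order: both quinolinones are bought; pyran B forms first, then ring C and pyran A in one operation.
- Enabling feature: the CH2–C(CH3)(O) bond of ring C ends at the ketal-level carbon of pyran B, and the CH–CH bond is the C3–C4 bond of pyran A beside the enolic C3=C4–O unit of quinolinone A. A 3-acetyl-4-oxyquinolinone can therefore act first through its CH3 as a carbon nucleophile and then through its C=O as an electrophile toward an alkene held 1,3-diaxially on pyran B.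

Key step: step 5

Assumption: the (R,R)-diamine in step 1 is taken to give the (R) adduct, as it does in the warfarin series, with the 2-methylpropenyl group taking the place and CIP rank of phenyl; if the sense is the opposite, the (S,S)-diamine is used in the same way.

## Route

Step 1
Reactants: 1 4-hydroxy-1-methylquinolin-2(1H)-one; 2 (3E)-6-methylhepta-3,5-dien-2-one
Product: 3 (R)-4-hydroxy-1-methyl-3-(6-methyl-2-oxohept-5-en-4-yl)quinolin-2(1H)-one (open keto form, in equilibrium with its cyclic hemiketals)
Conditions: (R,R)-1,2-diphenylethane-1,2-diamine (10 mol %), AcOH (10 equiv), THF, 23 °C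
Reagents that add atoms: none
Why: Amine-catalysed (iminium) enantioselective Michael addition of the vinylogous acid to the enone, the warfarin-type reaction; attack at C4 is expected because the competing 1,6-site is the fully substituted C6, and the hydrogen-bonded diamine iminium shields one enone face to set the (R) centre.

Step 2
Reactants: 3 (R)-4-hydroxy-1-methyl-3-(6-methyl-2-oxohept-5-en-4-yl)quinolin-2(1H)-one
Product: 4 (4R)-2-methoxy-2,6-dimethyl-4-(2-methylprop-1-en-1-yl)-2,3,4,6-tetrahydro-5H-pyrano[3,2-c]quinolin-5-one (both C2 epimers)
Conditions: MeOH, camphorsulfonic acid (5 mol %), 3 Å MS, 23 °C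
Reagents that add atoms: methanol, CO
Why: Acid-catalysed ketalisation of the ring-closed hemiketal tautomer (the known behaviour of warfarin-type adducts in acidic methanol) locks pyran B and makes the ketone carbon an oxocarbenium precursor; the ketal carbon forms as both epimers, which is immaterial because it is ionised in step 5, and the mild acid should leave the (R) centre and the trisubstituted alkene untouched.

Step 3
Reactants: 1 4-hydroxy-1-methylquinolin-2(1H)-one
Product: 5 3-acetyl-4-hydroxy-1-methylquinolin-2(1H)-one
Conditions: AcCl, AcOH, polyphosphoric acid, 90 °C
Reagents that add atoms: acetyl chloride, CC(=O)Cl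
Why: C-acylation of the vinylogous acid at C3 (O-acylation followed by acid-promoted Fries-type O-to-C acyl shift), the standard entry to 3-acyl-4-hydroxyquinolin-2-ones.

Step 4
Reactants: 5 3-acetyl-4-hydroxy-1-methylquinolin-2(1H)-one
Product: 6 1-methyl-4-(trimethylsilyloxy)-3-[1-(trimethylsilyloxy)ethenyl]quinolin-2(1H)-one
Conditions: TMSOTf (2.3 equiv), Et3N (2.6 equiv), Et2O, 0 → 23 °C; pentane, filtration under argon, used crude
Reagents that add atoms: trimethylsilyl trifluoromethanesulfonate, C[Si](C)(C)OS(=O)(=O)C(F)(F)F
Why: Soft enolisation silylates the acidic 4-OH and converts the acetyl group into its silyl enol ether, giving a 1,3-bis(silyloxy)-1,3-diene whose nucleophilic site is the terminal CH2; no stereocentre is formed.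

Step 5
Reactants: 4 (4R)-2-methoxy-2,6-dimethyl-4-(2-methylprop-1-en-1-yl)-2,3,4,6-tetrahydro-5H-pyrano[3,2-c]quinolin-5-one; 6 1-methyl-4-(trimethylsilyloxy)-3-[1-(trimethylsilyloxy)ethenyl]quinolin-2(1H)-one (1.5 equiv)
Product: 9 dehydro hexacycle (the target skeleton with a C=C bond between the two ring-fusion carbons of pyran A and ring C; pyran B bridge and its two stereocentres as in the target), via silyl keto adduct 7 (not isolated), via tertiary silyl ether 8 (not isolated)
Conditions: TMSOTf (0.3 equiv), 4 Å MS, CH2Cl2, −78 → 23 °C, then 40 °C
Reagents that add atoms: none
Why: Proposed new method: TMSOTf ionises ketal 4 to the cyclic oxocarbenium ion of pyran B, and the terminal CH2 of diene 6 adds to it in a vinylogous Mukaiyama addition (the closest known type for this half: additions of enol silanes and 1,3-bis(silyloxy)dienes to ketals and 2-alkoxychromans) to give 7. The silyl-activated acyl carbon of 7 is then attacked by the 2-methylpropenyl CH held 1,3-diaxially on pyran B in a carbonyl–olefin Prins closure (closest known type: Lewis-acid Prins and interrupted carbonyl–olefin metathesis reactions of aryl ketones with prenyl-type alkenes; the same bond set can be read as an inverse-demand hetero-Diels–Alder reaction of the silylated 3-acyl-4-oxyquinolinone heterodiene). Ring C closes by 6-exo attack of the alkene on the acyl carbon, pyran A closes when the 4-oxygen of quinolinone A captures the tertiary cation in a six-membered oxa-cyclisation with loss of its silyl group (8), and E1 loss of trimethylsilanol from the doubly activated tertiary ether toward the ring-fusion CH gives the tetrasubstituted 2H-pyran alkene of 9, as in the dehydration of 4-alkylchroman-4-ols to 4-alkyl-2H-chromenes. The one new stereocentre that survives, the methyl-bearing O–C carbon of pyran B, is fixed by the bridge: only the adduct with the acylmethyl arm cis to the alkenyl group can close, the trans adduct can return by acid-catalysed β-elimination and oxa-Michael re-addition of the quinolinone B oxygen, and the centre from step 1 is untouched. The step needs C-attack at the terminal carbon of 6 (secured by the bis-silyl dienol ether), Prins closure in preference to plain desilylation (favoured by the 1,3-diaxial proximity and by reversible silyl activation of the carbonyl), and elimination into pyran A instead of toward the ring C methylene (expected from the chromanol precedent and correctable by acid equilibration through the same cation).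

Step 6
Reactants: 9 dehydro hexacycle
Product: 10 target: pyran A cis-fused to ring C, with the two ring-fusion H atoms and the H on the benzylic bridgehead carbon all on the same face of ring C, and pyran B bridging ring C 1,3-diaxially on the opposite face
Conditions: H2 (50 bar), Pd(OH)2/C, EtOAc–AcOH (10:1), 40 °C
Reagents that add atoms: none
Why: Heterogeneous syn-hydrogenation of the 2H-pyran alkene (as in the reduction of N-methylflindersine-type 2,2-dimethyl-2H-pyrans to their dihydro compounds): the bicyclo[3.3.1]nonene core is V-shaped and its concave face is closed by the O–C=C bridge that carries quinolinone B, so both hydrogens should arrive from the convex face, which sets the two ring-fusion centres cis to each other with their H atoms cis to the bridgehead H; the quinolinone rings and the tertiary ethers should not be reduced.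

## Compound list

1 | 4-hydroxy-1-methylquinolin-2(1H)-one | Cn1c(=O)cc(O)c2ccccc12 | starting material
2 | (3E)-6-methylhepta-3,5-dien-2-one | CC(=O)/C=C/C=C(C)C | starting material
3 | (R)-4-hydroxy-1-methyl-3-(6-methyl-2-oxohept-5-en-4-yl)quinolin-2(1H)-one | CC(=O)C[C@H](C=C(C)C)c1c(O)c2ccccc2n(C)c1=O | intermediate
4 | (4R)-2-methoxy-2,6-dimethyl-4-(2-methylprop-1-en-1-yl)-2,3,4,6-tetrahydro-5H-pyrano[3,2-c]quinolin-5-one, both C2 epimers | COC1(C)C[C@H](C=C(C)C)c2c(O1)c1ccccc1n(C)c2=O | intermediate
5 | 3-acetyl-4-hydroxy-1-methylquinolin-2(1H)-one | CC(=O)c1c(O)c2ccccc2n(C)c1=O | intermediate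
6 | 1-methyl-4-(trimethylsilyloxy)-3-[1-(trimethylsilyloxy)ethenyl]quinolin-2(1H)-one | C=C(O[Si](C)(C)C)c1c(O[Si](C)(C)C)c2ccccc2n(C)c1=O | intermediate
7 | silyl keto adduct: pyran B carrying at its O–C(CH3) carbon a CH2–C(=O) arm to C3 of 1-methyl-4-(trimethylsilyloxy)quinolin-2-one, arm cis to the 2-methylprop-1-enyl group on the (R) carbon | C[Si](C)(C)Oc1c(C(=O)C[C@]2(C)C[C@H](C=C(C)C)c3c(O2)c2ccccc2n(C)c3=O)c(=O)n(C)c2ccccc12 | intermediate (not isolated)
8 | tertiary silyl ether hexacycle: ring C and pyran A closed, OSiMe3 on the ring-fusion carbon bonded to quinolinone A, H on the other ring-fusion carbon (epimers at these two carbons, both lost in the elimination) | Cn1c(=O)c2c(c3ccccc31)OC(C)(C)C1C2(O[Si](C)(C)C)C[C@]2(C)C[C@H]1c1c(c3ccccc3n(C)c1=O)O2 | intermediate (not isolated)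
9 | dehydro hexacycle: target skeleton with C=C between the two ring-fusion carbons of pyran A and ring C | Cn1c(=O)c2c(c3ccccc31)OC(C)(C)C1=C2C[C@]2(C)C[C@H]1c1c(c3ccccc3n(C)c1=O)O2 | intermediate
10 | target, all-cis bridged bis(pyranoquinolinone) | Cn1c(=O)c2c(c3ccccc31)OC(C)(C)[C@H]1[C@@H]2C[C@]2(C)C[C@H]1c1c(c3ccccc3n(C)c1=O)O2 | target

## Step count and risks

Total step count: 6. Longest linear sequence: 4 (steps 1, 2, 5, 6, or steps 3, 4, 5, 6).

**Step 5.** The cascade may stall after the first C–C bond (desilylation of the activated carbonyl without Prins closure), pyran B may open by β-elimination, or the final proton loss may go toward the ring C methylene. The fallback uses known reaction types only and sets out from 4 and 6. The TMSOTf-catalysed vinylogous Mukaiyama addition alone is run at −78 °C and quenched, giving after mild acid equilibration the keto enol F1 with the arm cis to the alkenyl group. NaBH4 in EtOH at −20 °C reduces the acyl carbonyl to the carbinol F2. Heating in toluene at 110 °C dehydrates it to the ortho-quinone methide of quinolinone A, which adds to the 2-methylpropenyl group in an intramolecular inverse-demand hetero-Diels–Alder reaction to give the saturated hexacycle F3 as ring-fusion epimers. DDQ in dioxane at 100 °C then dehydrogenates pyran A, as in the conversion of dihydropyranoquinolinones into their 2H-pyrans, and the route is rejoined at 9.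

**Step 6.** The tetrasubstituted alkene may resist reduction, the double bond may migrate before reduction, or face selectivity may be incomplete. The fallback sets out from 9 and uses ionic hydrogenation with CF3CO2H and Et3SiH in CH2Cl2: protonation at the CMe2-bearing alkene carbon gives the cation stabilised by the pyran A oxygen through quinolinone A, and hydride is delivered from the convex face. The configuration at the protonated carbon then depends on face-selective (and possibly reversible) protonation, so this is less secure than the syn-hydrogenation. It comes back to the route at 10.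

**Step 1.** The dienone may give some 1,6-addition, or the enantioselectivity may be low or of the opposite sense. The fallback sets out from 1 and 2: the Michael addition is run without a chiral catalyst (Et3N, MeOH, 60 °C, the classical warfarin-type condensation) to give the racemic adduct F4, the enantiomers are separated by preparative chiral-phase supercritical-fluid chromatography, and the (R) enantiomer rejoins the route at 3.

## Further compounds

F1 | step 5 | keto enol: desilylated cis adduct, pyran B carrying a CH2–C(=O) arm to C3 of 4-hydroxy-1-methylquinolin-2-one | Oc1c(C(=O)C[C@]2(C)C[C@H](C=C(C)C)c3c(O2)c2ccccc2n(C)c3=O)c(=O)n(C)c2ccccc12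
F2 | step 5 | carbinol: F1 with the acyl C=O reduced to CH–OH, both carbinol epimers | Oc1c(C(O)C[C@]2(C)C[C@H](C=C(C)C)c3c(O2)c2ccccc2n(C)c3=O)c(=O)n(C)c2ccccc12
F3 | step 5 | saturated hexacycle, epimers at the two ring-fusion carbons of pyran A and ring C | Cn1c(=O)c2c(c3ccccc31)OC(C)(C)C1C2C[C@]2(C)C[C@H]1c1c(c3ccccc3n(C)c1=O)O2
F0 | step 6 | none | none
F4 | step 1 | racemic 4-hydroxy-1-methyl-3-(6-methyl-2-oxohept-5-en-4-yl)quinolin-2(1H)-one | CC(=O)CC(C=C(C)C)c1c(O)c2ccccc2n(C)c1=O
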